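(Readings and results were generated by integration from invented constants, noise included.)

The free enzyme turns starting material into product, and what I want from each flask is how much work a charge of it does before it stops.

| flask | starting material | free enzyme | temperature | remark | time |
|---|---|---|---|---|---|
| spring | 0.11 M | 0.0027 mol% | 25 °C | run made earlier |  |
| autumn | 0.11 M | 0.004 mol% | 45 °C | run made earlier |  |
| winter | 0.22 M | 0.0054 mol% | 25 °C | run made earlier |  |
| Saturday's | 0.11 M | 0.0054 mol% | 30 °C |  | 2.5 h |
| Sunday's | 0.11 M | 0.0054 mol% | 60 °C |  | 2.5 h |
| Tuesday's | 0.11 M | 0.0054 mol% | 45 °C |  | 2.5 h |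
| Monday's | 0.11 M | 0.0054 mol% |  | at 60 °C until 50 min, from then on at 30 °C | 2.5 h |

- spring (time / min: product / %): 10.0: 8.0; 15.0: 10.9; 25.0: 18.0; 40.0: 27.7; 80.0: 49.7; 120: 65.5
- autumn (time / min: product / %): 5.00: 13.3; 8.00: 19.4; 12.0: 27.2; 20.0: 37.8; 40.0: 53.7; 60.0: 60.2
- winter (time / min: product / %): 10.0: 21.2; 30.0: 55.4; 60.0: 85.0; 80.0: 94.2; 120: 99.8

(scatter of a reading: 0.5 percentage points)

- the numbers in the tables scatter by 0.5 percentage points (one standard deviation)

* the flask that comes out highest in amount of product, in percent of the starting material charged, or "all alike" when all lie within 1.5 percentage points (Saturday's / Sunday's / Tuesday's / Monday's / all alike)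
* product at the end, in percent of the starting material charged, Saturday's
* product at the end, in percent of the starting material charged, Sunday's
* product at the end, in percent of the starting material charged, Tuesday's
* product at the end, in percent of the starting material charged, Monday's

I write X for the fraction of starting material converted and c for its starting concentration, and I define the budget Θ as minus the logarithm of the fraction left plus cX/Km, where Km is the Michaelis constant. With a Michaelis–Menten rate, and for as long as the enzyme stays active, Θ grows in step with enzyme concentration (loading times c) multiplied by time.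

So what is Km? Spring at 120 min and winter at 30.0 min have equal enzyme concentration times time, so if the enzyme lasts that long at 25 °C their budgets match, and their readings give Km = 0.194 M.

Does the enzyme last when warm? In autumn Θ reads 0.689, 1.07 and 1.26 at 20.0 min, 40.0 min and 60.0 min, so the last gain is half the one before. I read this as the enzyme dying, and gains that keep halving add up to one more last gain, which gives the ceiling budget Θ∞, the total work of a charge and a close relative of the total turnover number, of 1.45 for autumn.

At one temperature and one c, Θ∞ should scale with loading, so Tuesday's gets 1.96. Its 2.5 h is 7.50 such steps, which spends nearly all of it, and solving for X, I expect 78.2 %.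

Can Saturday's beat that? At spring's pace, with no credit for the warmer bath, its Θ reaches 3.59, more than Tuesday's ceiling, so I put Saturday's ahead of Tuesday's, provided its enzyme lasts at 30 °C. The earlier runs go up to 45 °C, so I have no ceiling to scale for Sunday's at 60 °C or for Monday's, which starts at 60 °C.

The forecast names Saturday's as highest, with 97.5 % there, 79 % on Tuesday's against my 78.2 %, and 11 % on Sunday's, where “the enzyme dies within minutes”, and 11 % on Monday's.

The flasks give 98.3 % on Saturday's, 80.1 % on Tuesday's, 2.95 % on Sunday's and 2.95 % on Monday's, so Saturday's comes out highest, and the forecast's Sunday's figure stands 8.1 percentage points above.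

    free enzyme → unfolded enzyme (k = 0.0130 h⁻¹, Ea = 264 kJ mol⁻¹)
    starting material + free enzyme → product + free enzyme, rate k2*[starting material]*[free enzyme]/(1 + ([starting material]/Km2)) (0.160 M, k = 3.40 × 10⁵ M⁻¹ h⁻¹, Ea = 39.0 kJ mol⁻¹)
    free enzyme ⇌ dormant form (K = 0.560, k = 0.0440 h⁻¹, Ea = 98.0 kJ mol⁻¹, ΔH = −18.0 kJ mol⁻¹)
    (constants at 30 °C)

At 2.50 h Tuesday's holds, of the enzyme charged, 2.20 % free enzyme, 93.8 % unfolded enzyme and 4.01 % dormant form, and its conversion corresponds to Θ = 2.07, a little above the 1.96 scaled from autumn's Θ∞.

The same rule goes to a neighbour of Monday's charged with 0.014 mol% of free enzyme: Monday's Θ of 0.0466 scales with loading to 0.121, which, taking the logarithm as X itself at so small a conversion, means 7.72 %. The computed neighbour gives 7.53 %.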